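## The problem

The target (14) is a trans-fused hydroazulene. The five-membered ring is C1(CH3)–C2–C3–C4(OH)(i-Pr)–C5(H) and the seven-membered ring is C5–C6(O-angeloyl)–C7–C8(CH3)–C9–C10(OH)–C1, with an epoxide across C8–C9. Seven of the ten ring carbons are stereogenic: quaternary C1 (CH3 β), the tertiary carbinol C4 (OH β, i-Pr α), C5 (H α), C6 (O α), C8 and C9 (epoxide O α) and C10 (OH α). The C10 hydroxyl is cis to the epoxide and can deliver the oxidant to C8=C9. The angular methyl group projects over the β face of both C6 and C10, so reagents reach C6 from the α face as required, but the same bias sends hydride to the α face of a C10 ketone, which is the wrong side. The C4 hydroxyl is β and anti to C10 across the ring fusion, so it cannot correct this. The (Z)-2-methylbut-2-enoate isomerises to the tiglate with base, nucleophiles or heat. The trisubstituted epoxide, flanked by a free hydroxyl and facing the C4 hydroxyl across the ring, will not survive acid. The tertiary alcohol dehydrates easily. Ester and epoxide therefore come last, under near-neutral conditions. The feature that makes the key step possible is that the fifteen skeletal carbons form an unbranched head-to-tail farnesyl chain, C10–C9=C8(CH3)–C7–C6–C5=C1(CH3)–C2–C3–C4=C(CH3)2. Only the bonds C1–C10 and C4–C5 are missing, and C4 is where the cationic cascade ends, so its hydroxyl can come from water.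

## Retrosynthesis

14 to 13. The two C–O bonds of the epoxide are cut first, leaving the allylic alcohol 13. The C10 hydroxyl is allylic to C8=C9 and on the face the epoxide must occupy, so a metal-bound peroxide held by that hydroxyl gives the cis epoxy alcohol without relying on the shape of the ring. Cutting the ester first would leave two secondary hydroxyls to tell apart. The forward reaction must spare the electron-poor angelate alkene and avoid acid.

13 to 12. The C10–H bond is cut, giving the enone 12. The C10 carbonyl is needed earlier as the activating group for C6, so it is there anyway. The forward reaction must put hydride on the β face, next to the angular methyl, which substrate control will not do reliably. A chiral oxazaborolidine is therefore asked to decide the face.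

12 to 9 and 10. The ester C–O bond is cut to the hydroxy enone 9 and angelic acid 10. At this stage the C6 hydroxyl is the only secondary one, the C4 hydroxyl being tertiary and inert to acylation. The forward reaction must not isomerise the (Z)-ester and must not eliminate the δ-oxygen of the enone.

9 to 6. The C6–O bond is cut. C6 is not allylic in the daucene skeleton, and radical or tether chemistry from the C4 hydroxyl would reach the isopropyl methyls, C7 or the angular methyl first. Seen from a C10 carbonyl, however, C6 is the δ-carbon of the dienone 6, and a boron nucleophile adds there because the β-carbon C8 is fully substituted. The forward reaction must add from the α face and return the double bond to C8=C9.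

6 to 5 to 4. Removing the C6=C7 unsaturation gives enone 5, and removing the C10 oxygen gives the cyclase product 4. Both forward steps are oxidations guided by the C8=C9 double bond: allylic oxidation at the methylene next to the CH end of the alkene, then dehydrogenation through the dienol. Since C1 is quaternary, 5 can only enolise toward C7, so the dienone can only be the linear one.

4 to 3. The bonds C1–C10 and C4–C5 and the C4–O bond are cut together, which opens both rings and returns farnesyl diphosphate 3. No other cut removes two rings and three stereocentres at once. What is asked of the forward reaction is large: seven- instead of six-membered closure, a single 1,2-hydride shift, and water capture at C4. Only an enzyme active site can supply that.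

3 to 1. The P–O–C bond is cut to farnesol 1, a commercial C15 alcohol with both trisubstituted double bonds already E.

## Roads not taken

Alternative 1: The seven-membered ring is cut at C8–C9 and C9–C10, removing C9. This leaves the trimethylsilyl enol ether A1 of a trans-fused six–five ketone that already carries the C4 carbinol, the isopropyl group and the C6 oxygen. In the forward direction dibromocarbene (CHBr3, KOt-Bu) adds to the enol ether and the dibromocyclopropane opens to the bromo enone A2. The insertion is regiospecific and gives the C10 carbonyl and the C8=C9 double bond together, in the arrangement of 12. The C6 oxygen is in place before the ring is expanded, so steps 3 to 5 of the chosen plan have no counterpart, and no enzyme has to be found. In these respects this road is better. Its weak points are that A1 needs a long substrate-controlled build (quaternary C1, tertiary C4 carbinol, C6 carbinol, trans fusion), that the C9 bromine must be removed without touching the enone, and that the C10 carbinol problem is unchanged. Against its reliability the chosen plan sets brevity: the whole skeleton and three stereocentres in two steps from a C15 alcohol.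

Alternative 2: The five-membered ring is cut at C4–C5, giving the achiral aldehyde–dione A3. A chiral triazolylidene carbene converts the aldehyde into its Breslow intermediate, which adds to one of the two enantiotopic ring ketones and gives the ketol A4. The merit is a catalytic, small-molecule, enantioselective creation of quaternary C1 by desymmetrisation. For this target the oxidation pattern is inverted: A4 has hydroxyl at C5 where 14 has hydrogen, and a ketone at C4 where 14 has the isopropyl carbinol. The fusion is cis, and the seven-membered ring lacks the C8 methyl, the C8=C9 double bond and the C6 oxygen. A4 is therefore a much earlier intermediate than 4, and the road is the longest of the four. Its advantage over the chosen plan is only that its catalyst already exists.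

Alternative 3: The bonds C1–C5 and C5–C6 are cut, so that C5 becomes a carbene carbon and C1, C6–C10 an arene. The diazoketone A5 is decomposed by Rh2(S-PTTL)4; cyclopropanation of the arene and opening of the norcaradiene give the azulenone A6. This reaches a bicyclic core in about three steps, with the C8 methyl, oxygen at C4 and C10, and double bonds at C6=C7 and C8=C9 where oxygen is needed. In step count to the bicycle it matches the chosen plan, and it needs no enzyme. Its weak points are serious for 14. C1 is an sp2 carbon without its methyl, so the quaternary centre must be made later, trans to H5. The only stereocentre, C5, is α to a ketone and allylic and is easily lost. Asymmetric induction for this substitution pattern is not assured, and three double bonds must be told apart. The chosen plan delivers C1, C4 and C5 together and fixed, and sets against the pre-placed C6=C7 unsaturation of A6 its own three-step relay to C6.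

Key step: step 2

Assumption (numbering and faces): ring atoms are numbered as in the first section; β is the face of the C1 methyl group and α the face of H5; every bicyclic compound of the route is trans-fused (CH3-1 β, H-5 α).
Assumption (salt form): 3 is isolated and used as its ammonium salt and is drawn as the free acid.

## Route

Step 1
Reactants: 1 (2E,6E)-farnesol
Product: 3 (2E,6E)-farnesyl diphosphate, via farnesyl monophosphate 2 (not isolated)
Conditions: Cl3CCN, (Et3NH)2HPO4, MeCN, rt; NH4+ ion exchange; cellulose chromatography (i-PrOH/aq. NH3)
Reagents that add atoms: bis(triethylammonium) hydrogen phosphate, CC[NH+](CC)CC.CC[NH+](CC)CC.OP(=O)([O-])[O-]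
Why: Cramer-type phosphorylation: trichloroacetonitrile activates phosphate as its imidoyl ester, which phosphorylates the primary allylic alcohol and then the monophosphate 2. The conditions are neutral, so the allylic system is not transposed and both E double bonds are kept; the diphosphate is separated from mono- and triphosphate by chromatography.

Step 2
Reactants: 3 (2E,6E)-farnesyl diphosphate
Product: 4 dauc-8-en-4β-ol
Conditions: recombinant sesquiterpene cyclase (dauc-8-en-4β-ol synthase), MgCl2, HEPES buffer pH 7.5, 30 °C, pentane overlay
Reagents that add atoms: water, O
Why: Proposed new method: the closest known reaction is the carotol-synthase cyclisation of 3, which forms the same two C–C bonds but lets a second hydride shift carry the cation to C5 before water adds; here the cascade must stop one shift earlier, which calls for an enzyme found by mining daucane-producing Apiaceae or evolved from the carotol enzyme. Mg2+-assisted loss of diphosphate, return to the tertiary allylic (nerolidyl) ion pair and rotation about C8–C9 give the cisoid allyl cation; its terminus C10 is attacked by C1 of the central double bond while C5 is attacked by C4 of the distal double bond, then hydride moves from C4 to the isopropyl carbon and water adds to the C4 cation. The seven-membered ring closes by 7-endo-trig attack (C1–C10) and the five-membered ring by 5-exo-trig attack (C4–C5). C1 and C5 are set together by anti addition of C10 and C4 across the E-configured central double bond, which can only give the trans relation of methyl and H5, and their absolute sense follows from the face of that alkene the folded chain presents to C10. C4 is set by the side from which bound water reaches the cation (β). The step needs seven- over six-membered closure and quench by water at C4 instead of a further shift or proton loss; nothing in the substrate secures either (acid in solution gives bisabolyl products), so control lies entirely with the active-site contour, the concerted closure avoiding a free secondary cation at C5.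

Step 3
Reactants: 4 dauc-8-en-4β-ol
Product: 5 4β-hydroxydauc-8-en-10-one
Conditions: Rh2(cap)4 (dirhodium tetrakis(caprolactamate), 1 mol %), t-BuOOH (70% aq.), ClCH2CH2Cl, 40 °C
Reagents that add atoms: tert-butyl hydroperoxide, CC(C)(C)OO
Why: Dirhodium-catalysed allylic oxidation with tert-butyl hydroperoxide: the tert-butylperoxy radical abstracts a C10 hydrogen, since this gives the allyl radical with a tertiary terminus, and the mixed peroxide formed at the secondary C10 end collapses to the β,β-disubstituted enone. The tertiary alcohol is inert and no stereocentre is touched.

Step 4
Reactants: 5 4β-hydroxydauc-8-en-10-one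
Product: 6 4β-hydroxydauca-6,8-dien-10-one
Conditions: chloranil, t-BuOH, reflux
Reagents that add atoms: none
Why: Quinone dehydrogenation of a β-alkyl enone to the linear dienone, the reaction that turns steroidal 4-en-3-ones into 4,6-dien-3-ones: the enone enolises toward C7 and chloranil takes hydride from C6. C1 is quaternary, so no cross-conjugated isomer can form, and the medium is neutral enough for the tertiary alcohol.

Step 5
Reactants: 6 4β-hydroxydauca-6,8-dien-10-one
Product: 9 4β,6α-dihydroxydauc-8-en-10-one, via allylboronate 7 (not isolated), via deconjugated hydroxy ketone 8 (not isolated)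
Conditions: CuCl (5 mol %), NaOt-Bu (10 mol %), DPEphos, B2pin2, MeOH, THF, rt; then NaBO3·4H2O, THF/H2O, rt; then DBU (cat.), CH2Cl2, 0 °C
Reagents that add atoms: sodium perborate, [Na+].[O-]B1OO1
Why: Copper-catalysed 1,6-conjugate borylation, directed to C6 because the β-carbon C8 is fully substituted, then C–B oxidation with retention and base-mediated return of the double bond into conjugation. The boryl–copper reagent adds to C6 from the α face, since the angular methyl sits directly over the β face of C6 while only H5 flanks the α face; this sets C6.

Step 6
Reactants: 9 4β,6α-dihydroxydauc-8-en-10-one; 10 angelic acid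
Product: 12 6α-angeloyloxy-4β-hydroxydauc-8-en-10-one, via Yamaguchi mixed anhydride 11 (not isolated)
Conditions: 10, 2,4,6-Cl3C6H2COCl, Et3N, PhMe, rt; then 9, PhMe, 70 °C
Reagents that add atoms: none
Why: Yamaguchi esterification through the mixed anhydride, which transfers the less hindered angeloyl group to the only secondary hydroxyl; the tertiary C4 hydroxyl does not react. Leaving out the nucleophilic pyridine catalyst limits Z to E isomerisation of the ester, and the weak amine base does not eliminate the δ-oxygen.

Step 7
Reactants: 12 6α-angeloyloxy-4β-hydroxydauc-8-en-10-one
Product: 13 6α-angeloyloxydauc-8-ene-4β,10α-diol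
Conditions: (S)-2-methyl-CBS-oxazaborolidine (0.3 equiv), catecholborane, PhMe, −78 to −40 °C; MeOH, pH 7 buffer
Reagents that add atoms: none
Why: Corey–Bakshi–Shibata reduction: the catalyst boron binds the carbonyl lone pair on the side of the vinylic C9–H, away from quaternary C1, and in that arrangement the (S)-catalyst delivers hydride to the β face, giving the 10α-alcohol. The substrate bias is modest (H5 and the 6α-ester crowd the α face, the angular methyl the β face), so the catalyst should decide; catecholborane at low temperature leaves the ester alone and reduces the s-trans enone 1,2.

Step 8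
Reactants: 13 6α-angeloyloxydauc-8-ene-4β,10α-diol
Product: 14 target
Conditions: VO(acac)2 (5 mol %), t-BuOOH (decane), CH2Cl2, 0 °C
Reagents that add atoms: tert-butyl hydroperoxide, CC(C)(C)OO
Why: Vanadium-catalysed hydroxyl-directed epoxidation of an allylic alcohol: the peroxide bound to vanadium is held by the 10α-alkoxide and transfers oxygen to the same face of C8=C9, setting C8 and C9 as the 8α,9α-epoxide. The angelate double bond is electron-poor and undirected and is not attacked.

## Compound list

1 | (2E,6E)-farnesol | CC(C)=CCC/C(C)=C/CC/C(C)=C/CO | starting material
2 | (2E,6E)-farnesyl monophosphate | CC(C)=CCC/C(C)=C/CC/C(C)=C/COP(=O)(O)O | intermediate (not isolated)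
3 | (2E,6E)-farnesyl diphosphate | CC(C)=CCC/C(C)=C/CC/C(C)=C/COP(=O)(O)OP(=O)(O)O | intermediate
4 | dauc-8-en-4β-ol (1β-CH3, 5α-H, 4α-isopropyl) | CC1=CC[C@@]2(C)CC[C@@](O)(C(C)C)[C@@H]2CC1 | intermediate
5 | 4β-hydroxydauc-8-en-10-one | CC1=CC(=O)[C@@]2(C)CC[C@@](O)(C(C)C)[C@@H]2CC1 | intermediate
6 | 4β-hydroxydauca-6,8-dien-10-one | CC1=CC(=O)[C@@]2(C)CC[C@@](O)(C(C)C)[C@@H]2C=C1 | intermediate
7 | 4β-hydroxy-6α-(4,4,5,5-tetramethyl-1,3,2-dioxaborolan-2-yl)dauc-7-en-10-one | CC=1CC(=O)[C@@]2(C)CC[C@@](O)(C(C)C)[C@@H]2[C@@H](B3OC(C)(C)C(C)(C)O3)C=1 | intermediate (not isolated)
8 | 4β,6α-dihydroxydauc-7-en-10-one | CC=1CC(=O)[C@@]2(C)CC[C@@](O)(C(C)C)[C@@H]2[C@@H](O)C=1 | intermediate (not isolated)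
9 | 4β,6α-dihydroxydauc-8-en-10-one | CC1=CC(=O)[C@@]2(C)CC[C@@](O)(C(C)C)[C@@H]2[C@@H](O)C1 | intermediate
10 | angelic acid, (Z)-2-methylbut-2-enoic acid | C/C=C(/C)C(=O)O | starting material
11 | (Z)-2-methylbut-2-enoic 2,4,6-trichlorobenzoic anhydride | C/C=C(/C)C(=O)OC(=O)c1c(Cl)cc(Cl)cc1Cl | intermediate (not isolated)
12 | 6α-[(Z)-2-methylbut-2-enoyloxy]-4β-hydroxydauc-8-en-10-one | C/C=C(/C)C(=O)O[C@H]1CC(C)=CC(=O)[C@@]2(C)CC[C@@](O)(C(C)C)[C@H]12 | intermediate
13 | 6α-[(Z)-2-methylbut-2-enoyloxy]dauc-8-ene-4β,10α-diol | C/C=C(/C)C(=O)O[C@H]1CC(C)=C[C@@H](O)[C@@]2(C)CC[C@@](O)(C(C)C)[C@H]12 | intermediate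
14 | 6α-[(Z)-2-methylbut-2-enoyloxy]-8α,9α-epoxydaucane-4β,10α-diol | C/C=C(/C)C(=O)O[C@H]1C[C@@]2(C)O[C@H]2[C@@H](O)[C@@]2(C)CC[C@@](O)(C(C)C)[C@H]12 | target

## Step count and risks

Total steps: 8. Longest linear sequence: 8 steps, from 1 to 14; 10 enters in step 6.

Step 2 (key step, proposed new method). The likeliest failure is that no enzyme with this product profile is found, or that a candidate lets the cation move on to C5 (carotol-type product), loses a proton (daucene) or closes the six-membered ring, because the substrate itself favours all of these.

Step 7. The failure to expect is poor facial selectivity: the oxazaborolidine must deliver hydride next to the angular methyl, and the substrate's own preference for α-face attack may erode or reverse the outcome. A subsequent step would then direct the epoxide to the wrong face. The fallback sets out from 12 and returns at 13. Luche reduction (NaBH4, CeCl3·7H2O, MeOH) is expected to favour the 10β-epimer, 6α-angeloyloxydauc-8-ene-4β,10β-diol F1. Mitsunobu inversion with 4-nitrobenzoic acid, PPh3 and diisopropyl azodicarboxylate gives the 10α-(4-nitrobenzoate) F2, and brief methanolysis (K2CO3, MeOH, 0 °C) of the activated ester gives 13. The displacement is at a hindered allylic carbon, so SN2′ attack at C8 and elimination are its own risks.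

Step 5. After the borylation the dienolate is protonated at C9, so the double bond must be moved back into conjugation. In a seven-membered ring the conjugated enone is only modestly favoured over the β,γ-isomer, and the base may also expel the δ-hydroxyl to regenerate 6. Addition at C8 and epimerisation at C5 are lesser risks. The fallback avoids the dienolate. It sets out from 6 and returns at 9. Dimethyldioxirane in acetone at 0 °C should epoxidise the more electron-rich γ,δ-double bond from the α face to give 6α,7α-epoxy-4β-hydroxydauc-8-en-10-one F3. Hydrogenolysis with zerovalent palladium (Pd2(dba)3, n-Bu3P, HCO2H, Et3N, dioxane) opens the allylic C7–O bond and delivers hydride to C7, giving 9 directly as the conjugated enone.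

Step 3. The risk is loss of regiocontrol: hydrogen abstraction at C7 instead of C10, or capture of the peroxy radical at tertiary C8, which gives a peroxide that cannot become an enone. The fallback builds the C10 carbonyl by transposition. It sets out from 4 and returns at 5. Hydroxyselenation (PhSeCl, H2O, MeCN) gives 9α-(phenylselanyl)daucane-4β,8β-diol F4. Oxidation with H2O2 gives the selenoxide F5, which eliminates toward C10 to give dauc-9-ene-4β,8β-diol F6. Pyridinium chlorochromate, C5H5NH[CrO3Cl], then effects oxidative 1,3-transposition of the tertiary allylic alcohol to 5. The configurations at C8 and C9 in F4 to F6 are erased in 5 and do not matter.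

## Further compounds

F1 | step 7 | 6α-[(Z)-2-methylbut-2-enoyloxy]dauc-8-ene-4β,10β-diol | C/C=C(/C)C(=O)O[C@H]1CC(C)=C[C@H](O)[C@@]2(C)CC[C@@](O)(C(C)C)[C@H]12
F2 | step 7 | 6α-[(Z)-2-methylbut-2-enoyloxy]-4β-hydroxydauc-8-en-10α-yl 4-nitrobenzoate | C/C=C(/C)C(=O)O[C@H]1CC(C)=C[C@@H](OC(=O)c3ccc(cc3)[N+](=O)[O-])[C@@]2(C)CC[C@@](O)(C(C)C)[C@H]12
F3 | step 5 | 6α,7α-epoxy-4β-hydroxydauc-8-en-10-one | CC1=CC(=O)[C@@]2(C)CC[C@@](O)(C(C)C)[C@@H]2[C@H]3O[C@H]31
F4 | step 3 | 9α-(phenylselanyl)daucane-4β,8β-diol | C[C@@]1(O)[C@@H]([Se]c3ccccc3)C[C@@]2(C)CC[C@@](O)(C(C)C)[C@@H]2CC1
F5 | step 3 | 9α-(phenylseleninyl)daucane-4β,8β-diol (mixture at selenium) | C[C@@]1(O)[C@@H]([Se+]([O-])c3ccccc3)C[C@@]2(C)CC[C@@](O)(C(C)C)[C@@H]2CC1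
F6 | step 3 | dauc-9-ene-4β,8β-diol | C[C@@]1(O)C=C[C@@]2(C)CC[C@@](O)(C(C)C)[C@@H]2CC1
A1 | alternative 1 | trimethylsilyl enol ether of the trans-fused six–five ketone with C4 triethylsilyl and C6 tert-butyldimethylsilyl ethers | CC1=C(O[Si](C)(C)C)[C@@]2(C)CC[C@@](O[Si](CC)(CC)CC)(C(C)C)[C@@H]2[C@@H](O[Si](C)(C)C(C)(C)C)C1
A2 | alternative 1 | 9-bromodauc-8-en-10-one with C4 triethylsilyl and C6 tert-butyldimethylsilyl ethers | CC1=C(Br)C(=O)[C@@]2(C)CC[C@@](O[Si](CC)(CC)CC)(C(C)C)[C@@H]2[C@@H](O[Si](C)(C)C(C)(C)C)C1
A3 | alternative 2 | 2-methyl-2-(3-oxopropyl)cycloheptane-1,3-dione | CC1(CCC=O)C(=O)CCCCC1=O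
A4 | alternative 2 | cis-fused 5-hydroxy-1-methylhydroazulene-4,10-dione | O=C1CCCC[C@]2(O)C(=O)CC[C@]12C
A5 | alternative 3 | 1-diazo-4-(2-methoxy-4-methylphenyl)butan-2-one | COc1cc(C)ccc1CCC(=O)C=[N+]=[N-]
A6 | alternative 3 | 8-methoxy-6-methyl-3,8a-dihydroazulen-1(2H)-one | COC1=C2CCC(=O)[C@@H]2C=CC(C)=C1
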